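All runs are simulated with made-up constants; noise was put on by code.

I had one loading to choose. Tuesday's and Thursday's flasks differ in free catalyst, Thursday's taking twice as much, and I wanted to know whether that extra catalyst puts target ahead of substrate within 20 h.

| setting | ash | oak | Thursday's | Tuesday's |
|---|---|---|---|---|
| substrate | 20 mM | 20 mM | 20 mM | 20 mM |
| coupling partner | 0.90 equiv | 0.90 equiv | 0.900 equiv | 0.900 equiv |
| free catalyst | 0.76 mol% | 1.3 mol% | 2 mol% | 1 mol% |
| remark | run made earlier | run made earlier |  |  |
| time |  |  | 20 h | 20 h |

| run | time / h | substrate / % | over-reaction product / % | catalyst intermediate D / % | target / % |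
|---|---|---|---|---|---|
| ash | 2.00 | 97.6 | 0 | 0 | 3.0 |
| ash | 4.00 | 95.2 | 0 | 0 | 8.4 |
| ash | 6.00 | 91.9 | 0 | 1.2 | 8.3 |
| ash | 8.00 | 86.9 | 0.5 | 0.2 | 10.6 |
| ash | 10.0 | 85.2 | 0 | 0 | 15.2 |
| oak | 0.833 | 97.4 | 0 | 3.3 | 1.2 |
| oak | 2.50 | 93.4 | 1.3 | 1.3 | 6.8 |
| oak | 5.00 | 85.5 | 0.5 | 0.1 | 13.2 |
| oak | 8.00 | 78.9 | 1.5 | 1.2 | 19.2 |
| oak | 10.0 | 73.3 | 3.0 | 2.6 | 23.0 |

(each reading ± 1 percentage point)

* which of these there is most of at the end, counted by the substrate in it, Thursday's (target / substrate / catalyst intermediate D / over-reaction product)
* which of these there is most of at the end, counted by the substrate in it, Tuesday's (target / substrate / catalyst intermediate D / over-reaction product)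
* final amount of the leader among these, as a percentage of the substrate charged, in Thursday's
* final amount of the leader among these, as a percentage of the substrate charged, in Tuesday's



I counted time in one-percent hours: hours stirred, times the loading, over 1 mol%. On that clock the last reading of the ash run stands at 7.60 h and that of the oak run at 13.0 h. Pooling the logarithm of substrate left at those two readings over their summed hours, I read a loss of 0.0229 h⁻¹, the fractional substrate loss per one-percent hour, a pseudo-first-order constant on this clock and a reading with scatter in it. Tuesday's flask gets 20 h on the clock and Thursday's 40.0 h, so I reckoned substrate at 63.3 % and 40.1 %.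

Over-reaction I treated as a correction to what is consumed. At its last reading the oak run showed over-reaction product as 11.5 % of target and over-reaction product together, a scattered reading, so I reckoned target at 32.5 % in Tuesday's flask, less than its substrate, and at 53.0 % in Thursday's flask, more than its substrate. With that share set at 23.0 %, Thursday's target still came to 46.1 %, above its substrate. So I chose Thursday's loading.

The forecast named target for Thursday's flask at 47 % and substrate for Tuesday's at 61 %, on the ground “so the rate is first order in catalyst”. It agreed with my leaders, though its Thursday's figure lay below mine.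

Thursday's flask ended with target at 51.0 % and substrate at 40.0 %. Tuesday's flask ended with substrate at 63.0 % and target at 33.4 %.

    coupling partner + free catalyst → catalyst intermediate A (k = 314 M⁻¹ h⁻¹)
    catalyst intermediate C → catalyst intermediate D (k = 92.9 h⁻¹)
    coupling partner + free catalyst + target → free catalyst + over-reaction product (k = 8750 M⁻² h⁻¹)
    catalyst intermediate A → catalyst intermediate B (k = 14.5 h⁻¹)
    catalyst intermediate D → free catalyst + target (k = 11.3 h⁻¹)
    substrate + catalyst intermediate B ⇌ catalyst intermediate C (K = 50.3 M⁻¹, k = 512 M⁻¹ h⁻¹)

The one constant had given substrate at 63.3 % for Tuesday's flask and 40.1 % for Thursday's, against the 63.0 % and 40.0 % found. A neighbour of Thursday's flask took 0.540 equiv of coupling partner. I scaled its clock by that charge over 0.900 equiv, which gave 24.0 h, and so substrate at 57.8 % and target at 37.3 %. That neighbour ended with substrate leading at 58.4 % and target at 37.2 %.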